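**Retrosynthetic overview**
1. The strategy rests on the 5,6-dihydro-2H-pyran-2-one ring (O1, C2–C6) with its cis C5–O-acyl/C6–alkyl pair, which is handled as a dihydropyran. The last moves are desilylation, oxidation of a C2 acetal to the lactone, and acylation of C5–OH with a bis-silylated (2E,4E,6S)-dienoic acid.
2. The 2-isopropoxy-2H-pyran comes from a cis-5-benzoyloxy-6-alkyl-2,3-dihydro-4H-pyran-4-one by 1,2-reduction and Ferrier transposition.
3. That pyranone, the only ring, is formed in one [4+2] cyclocondensation of the C6–C13 aldehyde (C6=O1) with (1E,3Z)-4-benzoyloxy-1-methoxy-3-silyloxybutadiene (C2–C5), making C5–C6 and O1–C2.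
4. Aldehyde: desymmetrised meso-2,4-dimethylglutaric anhydride (C7, C9), sp3–sp2 Negishi coupling for C10–C11, Sharpless epoxidation and reductive epoxide opening for the C11 carbinol.
5. Acid: auxiliary-controlled alkylation for C6', then Wittig and Horner–Wadsworth–Emmons olefinations.

Key step: step 14

**Remarks on the chemistry**
- Atom labels follow the target: lactone O1, C2(=O), C3=C4, C5, C6; chain C7–C13; acyl chain C1'–C8'. TES = triethylsilyl, TBS = tert-butyldimethylsilyl.
- Assumption: (DHQD)2AQN is taken to give the (2R,4S) half-ester in step 1; if the sense proves opposite, the pseudo-enantiomeric (DHQ)2AQN is used.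
- The acetal carbon C2 (steps 16–29) is expected as an anomer mixture and is left undefined in the SMILES; it becomes the lactone carbonyl in step 30. The C4 carbinol of the Luche product is drawn as the expected all-cis epimer and is erased in step 16.

**Route**

Step 1
Reactants: 1 meso-2,4-dimethylglutaric anhydride
Product: 2 (2R,4S)-5-methoxy-2,4-dimethyl-5-oxopentanoic acid
Conditions: (DHQD)2AQN (10 mol%), MeOH (10 equiv), Et2O, −30 °C
Reagents that add atoms: methanol, CO
Why: Cinchona-alkaloid-catalysed enantioselective methanolysis of the meso anhydride should differentiate the two enantiotopic carbonyls and so fix C7 and C9 in one operation.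

Step 2
Reactants: 2 (2R,4S)-5-methoxy-2,4-dimethyl-5-oxopentanoic acid
Product: 3 methyl (2S,4R)-5-hydroxy-2,4-dimethylpentanoate
Conditions: BH3·SMe2, THF, 0 °C → rt; aqueous work-up, used without storage
Reagents that add atoms: none
Why: Borane reduces the carboxylic acid chemoselectively in the presence of the methyl ester, giving the C10 alcohol while C6 stays at the ester level.

Step 3
Reactants: 3 methyl (2S,4R)-5-hydroxy-2,4-dimethylpentanoate
Product: 4 methyl (2S,4R)-5-iodo-2,4-dimethylpentanoate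
Conditions: I2, PPh3, imidazole, CH2Cl2, 0 °C
Reagents that add atoms: iodine, II
Why: Appel-type iodination of the primary alcohol is fast under neutral conditions and should outrun lactonisation of the δ-hydroxy ester.

Step 4
Reactants: 5 but-2-yn-1-ol
Product: 7 (Z)-3-iodobut-2-en-1-ol, via cyclic vinylaluminate 6 (not isolated)
Conditions: Red-Al, THF, 0 °C → rt; then I2, THF, −78 °C
Reagents that add atoms: iodine, II
Why: Hydroxyl-directed trans-hydroalumination of the propargylic alcohol places aluminium on C3 cis to CH2O, and iodinolysis with retention should give the Z-iodoalkene.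

Step 5
Reactants: 7 (Z)-3-iodobut-2-en-1-ol
Product: 8 triethyl{[(2Z)-3-iodobut-2-en-1-yl]oxy}silane
Conditions: TESCl, imidazole, CH2Cl2, 0 °C
Reagents that add atoms: chlorotriethylsilane, CC[Si](Cl)(CC)CC
Why: Standard silylation masks the hydroxyl proton so that it cannot quench the organozinc partner in step 6.

Step 6
Reactants: 4 methyl (2S,4R)-5-iodo-2,4-dimethylpentanoate; 8 triethyl{[(2Z)-3-iodobut-2-en-1-yl]oxy}silane
Product: 11 methyl (2S,4R,6Z)-8-hydroxy-2,4,6-trimethyloct-6-enoate, via alkylzinc iodide 9 (not isolated), via coupled triethylsilyl ether 10 (not isolated)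
Conditions: Zn dust (BrCH2CH2Br/TMSCl-activated), DMA, 40 °C; then 8, Pd(PPh3)4 (5 mol%), THF, rt → 50 °C; then 1 M HCl, THF, rt
Reagents that add atoms: none
Why: Zinc insertion into the primary iodide tolerates the ester, and sp3–sp2 Negishi coupling with the alkenyl iodide proceeds with retention of alkene geometry to form C10–C11, after which dilute acid removes the allylic TES ether.

Step 7
Reactants: 11 methyl (2S,4R,6Z)-8-hydroxy-2,4,6-trimethyloct-6-enoate
Product: 12 methyl (2S,4R)-5-[(2S,3R)-3-(hydroxymethyl)-2-methyloxiran-2-yl]-2,4-dimethylpentanoate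
Conditions: Ti(OiPr)4 (10 mol%), D-(−)-diethyl tartrate (12 mol%), t-BuOOH, 4 Å MS, CH2Cl2, −20 °C
Reagents that add atoms: tert-butyl hydroperoxide, CC(C)(C)OO
Why: Sharpless asymmetric epoxidation of the Z-trisubstituted (nerol-type) allylic alcohol with the D-tartrate should deliver oxygen to the face that makes C11 S under reagent control.

Step 8
Reactants: 12 methyl (2S,4R)-5-[(2S,3R)-3-(hydroxymethyl)-2-methyloxiran-2-yl]-2,4-dimethylpentanoate
Product: 13 methyl (2S,4R)-5-[(2S,3S)-3-(iodomethyl)-2-methyloxiran-2-yl]-2,4-dimethylpentanoate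
Conditions: I2, PPh3, imidazole, THF, 0 °C
Reagents that add atoms: iodine, II
Why: Appel-type iodination of the primary epoxy alcohol leaves the epoxide and both stereocentres untouched; the descriptor at the CH carbon changes only through priorities.

Step 9
Reactants: 13 methyl (2S,4R)-5-[(2S,3S)-3-(iodomethyl)-2-methyloxiran-2-yl]-2,4-dimethylpentanoate
Product: 14 methyl (2S,4R,6S)-6-hydroxy-2,4,6-trimethyloct-7-enoate
Conditions: Zn dust, MeOH, 60 °C
Reagents that add atoms: none
Why: Zinc-mediated reductive β-elimination of the 2,3-epoxy iodide opens the epoxide to the C12=C13 vinyl group and the tertiary C11 alcohol without touching the C11–O bond, so the configuration is retained.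

Step 10
Reactants: 14 methyl (2S,4R,6S)-6-hydroxy-2,4,6-trimethyloct-7-enoate
Product: 15 methyl (2S,4R,6S)-2,4,6-trimethyl-6-(triethylsilyloxy)oct-7-enoate
Conditions: TESOTf, 2,6-lutidine, CH2Cl2, −78 → 0 °C
Reagents that add atoms: triethylsilyl trifluoromethanesulfonate, CC[Si](CC)(CC)OS(=O)(=O)C(F)(F)F
Why: The silyl triflate silylates the hindered tertiary allylic alcohol under non-ionising basic conditions.

Step 11
Reactants: 15 methyl (2S,4R,6S)-2,4,6-trimethyl-6-(triethylsilyloxy)oct-7-enoate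
Product: 16 (2S,4R,6S)-2,4,6-trimethyl-6-(triethylsilyloxy)oct-7-enal
Conditions: DIBAL-H (1.1 equiv), CH2Cl2, −78 °C; MeOH, then aq. Rochelle salt; used at once
Reagents that add atoms: none
Why: Partial reduction of the α-branched methyl ester stops at the tetrahedral aluminium hemiacetal at −78 °C and should release the aldehyde on work-up without epimerising C7.

Step 12
Reactants: 17 (E)-1-methoxy-3-(trimethylsilyloxy)buta-1,3-diene
Product: 18 (3E)-4-methoxy-2-oxobut-3-en-1-yl benzoate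
Conditions: Pb(OBz)4 (prepared from Pb(OAc)4 and PhCO2H), CH2Cl2, 0 °C → rt
Reagents that add atoms: lead(IV) benzoate, O=C(O[Pb](OC(=O)c1ccccc1)(OC(=O)c1ccccc1)OC(=O)c1ccccc1)c1ccccc1
Why: Rubottom-type oxidation of the silyl dienol ether with a lead(IV) carboxylate acyloxylates the terminal CH2 and returns the α'-benzoyloxy enone.

Step 13
Reactants: 18 (3E)-4-methoxy-2-oxobut-3-en-1-yl benzoate
Product: 19 (1E,3Z)-4-benzoyloxy-1-methoxy-3-(trimethylsilyloxy)buta-1,3-diene
Conditions: TMSOTf, Et3N, Et2O, 0 °C; used fresh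
Reagents that add atoms: trimethylsilyl trifluoromethanesulfonate, C[Si](C)(C)OS(=O)(=O)C(F)(F)F
Why: Soft enolisation can occur only at the CH2OBz carbon and should give the Z enol silane, with silyloxy and benzoyloxy cis.

Step 14
Reactants: 16 (2S,4R,6S)-2,4,6-trimethyl-6-(triethylsilyloxy)oct-7-enal; 19 (1E,3Z)-4-benzoyloxy-1-methoxy-3-(trimethylsilyloxy)buta-1,3-diene
Product: 21 (2R,3S)-2-[(2S,4R,6S)-4,6-dimethyl-6-(triethylsilyloxy)oct-7-en-2-yl]-4-oxo-3,4-dihydro-2H-pyran-3-yl benzoate, via all-cis silyl enol ether cycloadduct 20 (not isolated)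
Conditions: 19 (1.5 equiv), Eu(fod)3 (10 mol%), CHCl3, rt; then TFA (cat.), CH2Cl2, 0 °C, NaHCO3 quench
Reagents that add atoms: none
Why: The Eu(III)-bound aldehyde and the electron-rich diene should combine in a concerted but asynchronous [4+2] cycloaddition (C5–C6 bonding ahead of O1–C2), the closest known reaction type being the lanthanide-catalysed cyclocondensation of aldehydes with 4-acyloxy-1-methoxy-3-silyloxybutadienes, after which acid expels MeOSiMe3 from 20 to unveil the enone. The single six-membered ring (O1, C2–C6) closes in the cycloaddition itself, both ring bonds forming suprafacially on diene and carbonyl, with no separate cyclisation. C5 and C6 are set cis by the endo mode: the Lewis acid sits anti to the alkyl chain on the carbonyl oxygen and occupies the exo position, so the chain lies endo, on the side of the benzoate that the Z enol geometry places outside on C5. The absolute sense at C6 is set by the C7 stereocentre through Felkin–Anh approach anti to the C8 chain, which gives the 6,7-syn (6R) isomer. The step needs endo and Felkin selectivity together; the first is secured by the mild, non-ionising lanthanide and the Z-acyloxy terminus, the second by the size difference between the C7 methyl and the β-branched chain and, if it needs reinforcing, by the matched enantiomer of Eu(hfc)3 in place of Eu(fod)3. Regiochemistry follows from the polarised diene, whose C5 terminus is the nucleophilic end and adds to the carbonyl carbon.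

Step 15
Reactants: 21 cis-5-benzoyloxy-6-alkyl-dihydropyran-4-one
Product: 22 (2R,3R,4R)-4-hydroxy-2-[(2S,4R,6S)-4,6-dimethyl-6-(triethylsilyloxy)oct-7-en-2-yl]-3,4-dihydro-2H-pyran-3-yl benzoate
Conditions: NaBH4, CeCl3·7H2O, MeOH, −78 °C
Reagents that add atoms: none
Why: Luche conditions give clean 1,2-reduction of the vinylogous ester carbonyl at a temperature where the benzoate neither cleaves nor migrates.

Step 16
Reactants: 22 all-cis 4-hydroxy-dihydropyranyl benzoate
Product: 23 (2R,3R)-2-[(2S,4R,6S)-4,6-dimethyl-6-(triethylsilyloxy)oct-7-en-2-yl]-6-(propan-2-yloxy)-3,6-dihydro-2H-pyran-3-yl benzoate (C6-anomer mixture)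
Conditions: i-PrOH (10 equiv), PPTS (10 mol%), CH2Cl2, 0 °C → rt
Reagents that add atoms: propan-2-ol, CC(C)O
Why: Acid-catalysed Ferrier rearrangement ionises the allylic C4–OH with help from the ring oxygen and traps the allyl oxocarbenium at C2, which moves the alkene to C3=C4 and removes the C4 stereocentre.

Step 17
Reactants: 23 2-isopropoxy-2H-pyranyl benzoate
Product: 24 (2R,3R)-2-[(2S,4R,6S)-4,6-dimethyl-6-(triethylsilyloxy)oct-7-en-2-yl]-6-(propan-2-yloxy)-3,6-dihydro-2H-pyran-3-ol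
Conditions: K2CO3 (0.3 equiv), MeOH, 0 °C → rt
Reagents that add atoms: none
Why: Base-catalysed transesterification removes the benzoate while the acetal and the tertiary TES ether are stable to methoxide, a cleavage that would not be possible once the enoate lactone is in place.

Step 18
Reactants: 25 (R)-4-benzyl-1,3-oxazolidin-2-one; 26 pent-4-enoyl chloride
Product: 27 (4R)-4-benzyl-3-(pent-4-enoyl)-1,3-oxazolidin-2-one
Conditions: Et3N, DMAP (10 mol%), CH2Cl2, 0 °C → rt
Reagents that add atoms: none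
Why: DMAP-catalysed N-acylation attaches the chiral auxiliary to the chain that will supply C6', C7' and C8'.

Step 19
Reactants: 27 (4R)-4-benzyl-3-(pent-4-enoyl)-1,3-oxazolidin-2-one
Product: 29 (4R)-4-benzyl-3-{(2S)-2-[(benzyloxy)methyl]pent-4-enoyl}-1,3-oxazolidin-2-one, via titanium Z-enolate 28 (not isolated)
Conditions: TiCl4, i-Pr2NEt, CH2Cl2, 0 °C; then BnOCH2Cl, 0 °C
Reagents that add atoms: benzyl chloromethyl ether, ClCOCc1ccccc1
Why: Evans alkylation of the chelated Z titanium enolate takes the alkoxymethyl electrophile on the face opposite the benzyl group of the (R)-auxiliary, which sets the future C6' centre.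

Step 20
Reactants: 29 alkylated imide
Product: 30 (2R)-2-[(benzyloxy)methyl]pent-4-en-1-ol
Conditions: LiBH4, MeOH (1 equiv), Et2O, 0 °C
Reagents that add atoms: none
Why: Reductive cleavage of the imide gives the primary alcohol and returns the auxiliary without touching the α-stereocentre.

Step 21
Reactants: 30 (2R)-2-[(benzyloxy)methyl]pent-4-en-1-ol
Product: 32 (2R)-2-[(benzyloxy)methyl]butane-1,4-diol, via ozonide 31 (not isolated)
Conditions: O3, CH2Cl2, −78 °C (indicator end-point); then NaBH4, MeOH, −78 °C → rt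
Reagents that add atoms: ozone, [O-][O+]=O
Why: Ozonolysis with reductive work-up converts the allyl group into the 2-hydroxyethyl arm (C7'–C8').

Step 22
Reactants: 32 (2R)-2-[(benzyloxy)methyl]butane-1,4-diol
Product: 33 (2S)-2-[(benzyloxy)methyl]-1,4-bis[(tert-butyldimethylsilyl)oxy]butane
Conditions: TBSCl (2.5 equiv), imidazole, DMF, rt
Reagents that add atoms: tert-butyldimethylsilyl chloride, CC(C)(C)[Si](C)(C)Cl
Why: Both primary hydroxyls are silylated in one operation, leaving the benzyl ether as the only differentiated arm.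

Step 23
Reactants: 33 bis-TBS benzyl ether
Product: 34 (2S)-4-[(tert-butyldimethylsilyl)oxy]-2-{[(tert-butyldimethylsilyl)oxy]methyl}butan-1-ol
Conditions: H2 (1 atm), 10% Pd/C, EtOAc, rt
Reagents that add atoms: none
Why: Neutral hydrogenolysis removes the benzyl ether without cleaving or migrating the TBS ethers.

Step 24
Reactants: 34 bis-TBS alcohol
Product: 35 (2R)-4-[(tert-butyldimethylsilyl)oxy]-2-{[(tert-butyldimethylsilyl)oxy]methyl}butanal
Conditions: Dess–Martin periodinane, NaHCO3, CH2Cl2, 0 °C → rt; used crude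
Reagents that add atoms: none
Why: Buffered Dess–Martin oxidation gives the α-branched aldehyde under non-basic conditions that should not epimerise it.

Step 25
Reactants: 35 bis-TBS aldehyde
Product: 36 (2E,4S)-6-[(tert-butyldimethylsilyl)oxy]-4-{[(tert-butyldimethylsilyl)oxy]methyl}-2-methylhex-2-enal
Conditions: Ph3P=C(CH3)CHO, toluene, 80 °C
Reagents that add atoms: 2-(triphenylphosphoranylidene)propanal, CC(C=O)=P(c1ccccc1)(c1ccccc1)c1ccccc1
Why: The stabilised formyl ylide gives the E trisubstituted enal (C4'=C5') in a Wittig reaction and is too weakly basic to epimerise the aldehyde.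

Step 26
Reactants: 36 bis-TBS enal
Product: 37 ethyl (2E,4E,6S)-8-[(tert-butyldimethylsilyl)oxy]-6-{[(tert-butyldimethylsilyl)oxy]methyl}-4-methylocta-2,4-dienoate
Conditions: (EtO)2P(O)CH2CO2Et, NaH, THF, 0 °C → rt
Reagents that add atoms: triethyl phosphonoacetate, CCOC(=O)CP(=O)(OCC)OCC
Why: Horner–Wadsworth–Emmons olefination of the enal installs the E C2'=C3' bond.

Step 27
Reactants: 37 ethyl dienoate
Product: 38 (2E,4E,6S)-8-[(tert-butyldimethylsilyl)oxy]-6-{[(tert-butyldimethylsilyl)oxy]methyl}-4-methylocta-2,4-dienoic acid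
Conditions: LiOH, THF/MeOH/H2O, rt; then 1 M HCl to pH 4, 0 °C
Reagents that add atoms: lithium hydroxide, [Li+].[OH-]
Why: Saponification of the ethyl ester spares the primary TBS ethers and the diene geometry.

Step 28
Reactants: 24 2-isopropoxy-2H-pyran-5-ol; 38 bis-TBS dienoic acid
Product: 40 (2R,3R)-2-[(2S,4R,6S)-4,6-dimethyl-6-(triethylsilyloxy)oct-7-en-2-yl]-6-(propan-2-yloxy)-3,6-dihydro-2H-pyran-3-yl (2E,4E,6S)-8-[(tert-butyldimethylsilyl)oxy]-6-{[(tert-butyldimethylsilyl)oxy]methyl}-4-methylocta-2,4-dienoate, via mixed trichlorobenzoic anhydride 39 (not isolated)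
Conditions: 2,4,6-Cl3C6H2COCl, Et3N, THF, rt; then 24, DMAP, toluene, rt
Reagents that add atoms: none
Why: Yamaguchi esterification acylates the hindered secondary allylic C5–OH with retention at C5, and the acid cannot deconjugate through a vinylketene because C4' carries no hydrogen.

Step 29
Reactants: 40 ester acetal
Product: 41 (2R,3R)-2-[(2S,4R,6S)-4,6-dimethyl-6-(triethylsilyloxy)oct-7-en-2-yl]-6-hydroxy-3,6-dihydro-2H-pyran-3-yl (2E,4E,6S)-8-[(tert-butyldimethylsilyl)oxy]-6-{[(tert-butyldimethylsilyl)oxy]methyl}-4-methylocta-2,4-dienoate (anomer mixture)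
Conditions: PPTS, acetone/H2O (4:1), rt → 40 °C
Reagents that add atoms: water, O
Why: Mild acid-catalysed hydrolysis exchanges the allylic isopropyl acetal for the lactol under conditions the silyl ethers and both esters should tolerate.

Step 30
Reactants: 41 lactol
Product: 42 (2R,3R)-2-[(2S,4R,6S)-4,6-dimethyl-6-(triethylsilyloxy)oct-7-en-2-yl]-6-oxo-3,6-dihydro-2H-pyran-3-yl (2E,4E,6S)-8-[(tert-butyldimethylsilyl)oxy]-6-{[(tert-butyldimethylsilyl)oxy]methyl}-4-methylocta-2,4-dienoate
Conditions: MnO2 (activated), CH2Cl2, rt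
Reagents that add atoms: none
Why: Manganese dioxide oxidises the allylic lactol to the α,β-unsaturated δ-lactone, which places the carbonyl at C2.

Step 31
Reactants: 42 tris-silylated lactone
Product: 43 CNP0227568.1, (2R,3R)-2-[(2S,4R,6S)-6-hydroxy-4,6-dimethyloct-7-en-2-yl]-6-oxo-3,6-dihydro-2H-pyran-3-yl (2E,4E,6S)-8-hydroxy-6-(hydroxymethyl)-4-methylocta-2,4-dienoate
Conditions: HF·pyridine, pyridine, THF, 0 °C → rt
Reagents that add atoms: none
Why: Buffered fluoride-mediated desilylation removes the two primary TBS ethers and the tertiary TES ether without opening the lactone or moving the allylic ester.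

**Compound list**
1 | meso-2,4-dimethylglutaric anhydride, (3R,5S)-3,5-dimethyloxane-2,6-dione | C[C@H]1C[C@@H](C)C(=O)OC1=O | starting material
2 | (2R,4S)-5-methoxy-2,4-dimethyl-5-oxopentanoic acid | OC(=O)[C@H](C)C[C@H](C)C(=O)OC | intermediate
3 | methyl (2S,4R)-5-hydroxy-2,4-dimethylpentanoate | OC[C@H](C)C[C@H](C)C(=O)OC | intermediate
4 | methyl (2S,4R)-5-iodo-2,4-dimethylpentanoate | IC[C@H](C)C[C@H](C)C(=O)OC | intermediate
5 | but-2-yn-1-ol | CC#CCO | starting material
6 | sodium 2,2-bis(2-methoxyethoxy)-3-methyl-2,5-dihydro-1,2-oxaaluminol-2-uide (cyclic vinylaluminate) | CC1=CCO[Al-]1(OCCOC)OCCOC.[Na+] | intermediate (not isolated)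
7 | (Z)-3-iodobut-2-en-1-ol | C/C(I)=C/CO | intermediate
8 | triethyl{[(2Z)-3-iodobut-2-en-1-yl]oxy}silane | C/C(I)=C/CO[Si](CC)(CC)CC | intermediate
9 | iodo[(2R,4S)-5-methoxy-2,4-dimethyl-5-oxopentyl]zinc | I[Zn]C[C@H](C)C[C@H](C)C(=O)OC | intermediate (not isolated)
10 | methyl (2S,4R,6Z)-2,4,6-trimethyl-8-(triethylsilyloxy)oct-6-enoate | CC[Si](CC)(CC)OC/C=C(C)\C[C@H](C)C[C@H](C)C(=O)OC | intermediate (not isolated)
11 | methyl (2S,4R,6Z)-8-hydroxy-2,4,6-trimethyloct-6-enoate | OC/C=C(C)\C[C@H](C)C[C@H](C)C(=O)OC | intermediate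
12 | methyl (2S,4R)-5-[(2S,3R)-3-(hydroxymethyl)-2-methyloxiran-2-yl]-2,4-dimethylpentanoate | OC[C@H]1O[C@@]1(C)C[C@H](C)C[C@H](C)C(=O)OC | intermediate
13 | methyl (2S,4R)-5-[(2S,3S)-3-(iodomethyl)-2-methyloxiran-2-yl]-2,4-dimethylpentanoate | IC[C@H]1O[C@@]1(C)C[C@H](C)C[C@H](C)C(=O)OC | intermediate
14 | methyl (2S,4R,6S)-6-hydroxy-2,4,6-trimethyloct-7-enoate | C=C[C@@](C)(O)C[C@H](C)C[C@H](C)C(=O)OC | intermediate
15 | methyl (2S,4R,6S)-2,4,6-trimethyl-6-(triethylsilyloxy)oct-7-enoate | C=C[C@@](C)(O[Si](CC)(CC)CC)C[C@H](C)C[C@H](C)C(=O)OC | intermediate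
16 | (2S,4R,6S)-2,4,6-trimethyl-6-(triethylsilyloxy)oct-7-enal | C=C[C@@](C)(O[Si](CC)(CC)CC)C[C@H](C)C[C@H](C)C=O | intermediate
17 | (E)-1-methoxy-3-(trimethylsilyloxy)buta-1,3-diene | CO/C=C/C(=C)O[Si](C)(C)C | starting material
18 | (3E)-4-methoxy-2-oxobut-3-en-1-yl benzoate | CO/C=C/C(=O)COC(=O)c1ccccc1 | intermediate
19 | (1E,3Z)-4-benzoyloxy-1-methoxy-3-(trimethylsilyloxy)buta-1,3-diene | CO/C=C/C(O[Si](C)(C)C)=C/OC(=O)c1ccccc1 | intermediate
20 | (2R,3S,6R)-2-[(2S,4R,6S)-4,6-dimethyl-6-(triethylsilyloxy)oct-7-en-2-yl]-6-methoxy-4-(trimethylsilyloxy)-3,6-dihydro-2H-pyran-3-yl benzoate (all-cis cycloadduct) | C=C[C@@](C)(O[Si](CC)(CC)CC)C[C@H](C)C[C@H](C)[C@H]1O[C@@H](OC)C=C(O[Si](C)(C)C)[C@H]1OC(=O)c1ccccc1 | intermediate (not isolated)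
21 | (2R,3S)-2-[(2S,4R,6S)-4,6-dimethyl-6-(triethylsilyloxy)oct-7-en-2-yl]-4-oxo-3,4-dihydro-2H-pyran-3-yl benzoate | C=C[C@@](C)(O[Si](CC)(CC)CC)C[C@H](C)C[C@H](C)[C@H]1OC=CC(=O)[C@H]1OC(=O)c1ccccc1 | intermediate
22 | (2R,3R,4R)-4-hydroxy-2-[(2S,4R,6S)-4,6-dimethyl-6-(triethylsilyloxy)oct-7-en-2-yl]-3,4-dihydro-2H-pyran-3-yl benzoate | C=C[C@@](C)(O[Si](CC)(CC)CC)C[C@H](C)C[C@H](C)[C@H]1OC=C[C@@H](O)[C@H]1OC(=O)c1ccccc1 | intermediate
23 | (2R,3R)-2-[(2S,4R,6S)-4,6-dimethyl-6-(triethylsilyloxy)oct-7-en-2-yl]-6-(propan-2-yloxy)-3,6-dihydro-2H-pyran-3-yl benzoate | C=C[C@@](C)(O[Si](CC)(CC)CC)C[C@H](C)C[C@H](C)[C@H]1OC(OC(C)C)C=C[C@H]1OC(=O)c1ccccc1 | intermediate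
24 | (2R,3R)-2-[(2S,4R,6S)-4,6-dimethyl-6-(triethylsilyloxy)oct-7-en-2-yl]-6-(propan-2-yloxy)-3,6-dihydro-2H-pyran-3-ol | C=C[C@@](C)(O[Si](CC)(CC)CC)C[C@H](C)C[C@H](C)[C@H]1OC(OC(C)C)C=C[C@H]1O | intermediate
25 | (R)-4-benzyl-1,3-oxazolidin-2-one | O=C1N[C@H](Cc2ccccc2)CO1 | starting material
26 | pent-4-enoyl chloride | C=CCCC(=O)Cl | starting material
27 | (4R)-4-benzyl-3-(pent-4-enoyl)-1,3-oxazolidin-2-one | C=CCCC(=O)N1C(=O)OC[C@H]1Cc1ccccc1 | intermediate
28 | trichlorotitanium (Z)-enolate of 27 | C=CC/C=C(\O[Ti](Cl)(Cl)Cl)N1C(=O)OC[C@H]1Cc1ccccc1 | intermediate (not isolated)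
29 | (4R)-4-benzyl-3-{(2S)-2-[(benzyloxy)methyl]pent-4-enoyl}-1,3-oxazolidin-2-one | C=CC[C@@H](COCc1ccccc1)C(=O)N1C(=O)OC[C@H]1Cc1ccccc1 | intermediate
30 | (2R)-2-[(benzyloxy)methyl]pent-4-en-1-ol | OC[C@H](COCc1ccccc1)CC=C | intermediate
31 | (2R)-3-(benzyloxy)-2-[(1,2,4-trioxolan-3-yl)methyl]propan-1-ol (ozonide) | OC[C@H](COCc1ccccc1)CC1OOCO1 | intermediate (not isolated)
32 | (2R)-2-[(benzyloxy)methyl]butane-1,4-diol | OC[C@H](COCc1ccccc1)CCO | intermediate
33 | (2S)-2-[(benzyloxy)methyl]-1,4-bis[(tert-butyldimethylsilyl)oxy]butane | CC(C)(C)[Si](C)(C)OC[C@H](COCc1ccccc1)CCO[Si](C)(C)C(C)(C)C | intermediate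
34 | (2S)-4-[(tert-butyldimethylsilyl)oxy]-2-{[(tert-butyldimethylsilyl)oxy]methyl}butan-1-ol | CC(C)(C)[Si](C)(C)OC[C@H](CO)CCO[Si](C)(C)C(C)(C)C | intermediate
35 | (2R)-4-[(tert-butyldimethylsilyl)oxy]-2-{[(tert-butyldimethylsilyl)oxy]methyl}butanal | CC(C)(C)[Si](C)(C)OC[C@H](C=O)CCO[Si](C)(C)C(C)(C)C | intermediate
36 | (2E,4S)-6-[(tert-butyldimethylsilyl)oxy]-4-{[(tert-butyldimethylsilyl)oxy]methyl}-2-methylhex-2-enal | O=C/C(C)=C/[C@@H](CO[Si](C)(C)C(C)(C)C)CCO[Si](C)(C)C(C)(C)C | intermediate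
37 | ethyl (2E,4E,6S)-8-[(tert-butyldimethylsilyl)oxy]-6-{[(tert-butyldimethylsilyl)oxy]methyl}-4-methylocta-2,4-dienoate | CCOC(=O)/C=C/C(C)=C/[C@@H](CO[Si](C)(C)C(C)(C)C)CCO[Si](C)(C)C(C)(C)C | intermediate
38 | (2E,4E,6S)-8-[(tert-butyldimethylsilyl)oxy]-6-{[(tert-butyldimethylsilyl)oxy]methyl}-4-methylocta-2,4-dienoic acid | OC(=O)/C=C/C(C)=C/[C@@H](CO[Si](C)(C)C(C)(C)C)CCO[Si](C)(C)C(C)(C)C | intermediate
39 | mixed anhydride of 38 with 2,4,6-trichlorobenzoic acid | Clc1cc(Cl)c(C(=O)OC(=O)/C=C/C(C)=C/[C@@H](CO[Si](C)(C)C(C)(C)C)CCO[Si](C)(C)C(C)(C)C)c(Cl)c1 | intermediate (not isolated)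
40 | (2R,3R)-2-[(2S,4R,6S)-4,6-dimethyl-6-(triethylsilyloxy)oct-7-en-2-yl]-6-(propan-2-yloxy)-3,6-dihydro-2H-pyran-3-yl (2E,4E,6S)-8-[(tert-butyldimethylsilyl)oxy]-6-{[(tert-butyldimethylsilyl)oxy]methyl}-4-methylocta-2,4-dienoate | C=C[C@@](C)(O[Si](CC)(CC)CC)C[C@H](C)C[C@H](C)[C@H]1OC(OC(C)C)C=C[C@H]1OC(=O)/C=C/C(C)=C/[C@@H](CO[Si](C)(C)C(C)(C)C)CCO[Si](C)(C)C(C)(C)C | intermediate
41 | (2R,3R)-2-[(2S,4R,6S)-4,6-dimethyl-6-(triethylsilyloxy)oct-7-en-2-yl]-6-hydroxy-3,6-dihydro-2H-pyran-3-yl (2E,4E,6S)-8-[(tert-butyldimethylsilyl)oxy]-6-{[(tert-butyldimethylsilyl)oxy]methyl}-4-methylocta-2,4-dienoate | C=C[C@@](C)(O[Si](CC)(CC)CC)C[C@H](C)C[C@H](C)[C@H]1OC(O)C=C[C@H]1OC(=O)/C=C/C(C)=C/[C@@H](CO[Si](C)(C)C(C)(C)C)CCO[Si](C)(C)C(C)(C)C | intermediate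
42 | (2R,3R)-2-[(2S,4R,6S)-4,6-dimethyl-6-(triethylsilyloxy)oct-7-en-2-yl]-6-oxo-3,6-dihydro-2H-pyran-3-yl (2E,4E,6S)-8-[(tert-butyldimethylsilyl)oxy]-6-{[(tert-butyldimethylsilyl)oxy]methyl}-4-methylocta-2,4-dienoate | C=C[C@@](C)(O[Si](CC)(CC)CC)C[C@H](C)C[C@H](C)[C@H]1OC(=O)C=C[C@H]1OC(=O)/C=C/C(C)=C/[C@@H](CO[Si](C)(C)C(C)(C)C)CCO[Si](C)(C)C(C)(C)C | intermediate
43 | CNP0227568.1, (2R,3R)-2-[(2S,4R,6S)-6-hydroxy-4,6-dimethyloct-7-en-2-yl]-6-oxo-3,6-dihydro-2H-pyran-3-yl (2E,4E,6S)-8-hydroxy-6-(hydroxymethyl)-4-methylocta-2,4-dienoate | C=C[C@@](C)(O)C[C@H](C)C[C@H](C)[C@H]1OC(=O)C=C[C@H]1OC(=O)/C=C/C(C)=C/[C@@H](CO)CCO | target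

**Step count**
Total: 31 steps. Longest linear sequence: 17 steps (1–3, 6–11, 14–17, 28–31).

**Steps most likely to fail**

Step 14. The endo preference may erode and the facial bias of the α-methyl aldehyde may be weak in the pericyclic manifold, giving C5/C6 isomer mixtures, and the centre α to the ketone may epimerise during acid unmasking.

Step 16. Protonation of the enol ether (simple addition of i-PrOH) or acid cleavage of the tertiary allylic silyl ether may compete with the allylic ionisation, which the neighbouring benzoate slows. The fallback replaces Brønsted-acid ionisation by neutral π-allyl chemistry. It sets out from 22: Ac2O/pyridine/DMAP would give the 4-O-acetyl derivative of 22 (all-cis acetate) F1; Pd-catalysed O-glycosylation of this glycal ester with zinc isopropoxide (Pd(OAc)2, 2-(di-tert-butylphosphino)biphenyl, i-PrOH/Et2Zn, THF, rt) should transpose the allyl system and comes back at 23.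

Step 29. Hydrolysis of the acetal may be slow because the C5 acyloxy group destabilises the oxocarbenium ion, so that silyl ether cleavage or acyl migration competes before the oxidation. The fallback changes the order of events and relies on a chemoselective oxidant. It sets out from 40: aqueous HF in MeCN (0 °C → rt) would remove all three silyl groups and hydrolyse the acetal in one operation to the lactol tetraol (2R,3R)-6-hydroxy-2-[(2S,4R,6S)-6-hydroxy-4,6-dimethyloct-7-en-2-yl]-3,6-dihydro-2H-pyran-3-yl (2E,4E,6S)-8-hydroxy-6-(hydroxymethyl)-4-methylocta-2,4-dienoate F2. Activated MnO2 in CH2Cl2 should then oxidise only the allylic lactol, leaving the saturated primary and the tertiary alcohols, and comes back at 43.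

**Further compounds**
F1 | step 16 | 4-O-acetyl derivative of 22 (all-cis acetate) | C=C[C@@](C)(O[Si](CC)(CC)CC)C[C@H](C)C[C@H](C)[C@H]1OC=C[C@@H](OC(C)=O)[C@H]1OC(=O)c1ccccc1
F2 | step 29 | (2R,3R)-6-hydroxy-2-[(2S,4R,6S)-6-hydroxy-4,6-dimethyloct-7-en-2-yl]-3,6-dihydro-2H-pyran-3-yl (2E,4E,6S)-8-hydroxy-6-(hydroxymethyl)-4-methylocta-2,4-dienoate | C=C[C@@](C)(O)C[C@H](C)C[C@H](C)[C@H]1OC(O)C=C[C@H]1OC(=O)/C=C/C(C)=C/[C@@H](CO)CCO
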